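The benzene ring of the chroman is built last, from acyclic pieces. That ring carries oxygen on C7 and C8a (meta to each other), the benzofuran on C5 and the pyran CH2 on the neighbouring C4a: the pattern of a 4-alkyl-5-arylcyclohexane-1,3-dione. One base-mediated operation joins a benzofuran-2-yl enone and a prenylmalonate by conjugate addition (C4a–C5) and intramolecular Claisen condensation (C8–C8a), closing that carbocycle with every substituent in place. The precursor is an (E)-4-(benzofuran-2-yl)but-3-en-2-one that already bears the 7-(1,1-dimethylallyl) group and two allyl-protected phenols. Decarboxylation, acid closure of the pyran, dehydrogenation and deallylation finish the synthesis.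

Key step: step 8

Remark: the two benzofuran phenols are carried as allyl ethers from step 1. Acetal groups would be cleaved, with release of a formaldehyde equivalent onto the nucleophilic 1,3-dione, by the acid that closes the pyran in step 10. Benzyl ethers could not be hydrogenolysed beside the vinyl group. Allyl ethers tolerate base, acid and enolate chemistry and leave under neutral Pd(PPh3)4 catalysis.
Remark: the sigmatropic step is run under mild Eu(fod)3 catalysis and not thermally. At about 200 °C a dimethylallyl group on this kind of ring is expected to move on to the para carbon C5, and the allyl ethers themselves would rearrange.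
Remark: the target has no stereocentre. The sp3 centres in 5, 9 and 17 to 24 arise without control and are all removed again, so these compounds are drawn without configuration.

Step 1
Reactants: 1 2,4,6-trihydroxybenzaldehyde
Product: 2 2-hydroxy-4,6-bis(prop-2-en-1-yloxy)benzaldehyde
Conditions: allyl bromide (2.1 equiv), K2CO3 (2.2 equiv), acetone, reflux
Reagents that add atoms: allyl bromide, C=CCBr
Why: Williamson etherification should take the para hydroxyl and one ortho hydroxyl and spare the other, because after the first ortho alkylation the remaining ortho hydroxyl is held in a hydrogen bond to the formyl oxygen and is far less nucleophilic.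

Step 2
Reactants: 2 2-hydroxy-4,6-bis(prop-2-en-1-yloxy)benzaldehyde; 3 prenyl bromide (1-bromo-3-methylbut-2-ene)
Product: 4 2-[(3-methylbut-2-en-1-yl)oxy]-4,6-bis(prop-2-en-1-yloxy)benzaldehyde
Conditions: K2CO3, DMF, 40 °C
Reagents that add atoms: none
Why: Williamson etherification (SN2 at the primary allylic bromide), in which the dipolar aprotic solvent frees the chelated phenoxide for O-alkylation.

Step 3
Reactants: 4 2-[(3-methylbut-2-en-1-yl)oxy]-4,6-bis(prop-2-en-1-yloxy)benzaldehyde
Product: 6 2-hydroxy-3-(2-methylbut-3-en-2-yl)-4,6-bis(prop-2-en-1-yloxy)benzaldehyde, via ortho-dienone 5 (not isolated)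
Conditions: Eu(fod)3 (10 mol %), CHCl3, 50 °C
Reagents that add atoms: none
Why: Aromatic Claisen rearrangement, in which the Eu(fod)3 chelate between the formyl oxygen and the prenyl ether oxygen weakens the O–CH2 bond so that the cation-stabilising prenyl unit shifts [3,3] with allylic inversion to the free ortho carbon C3, far below the temperature at which the unactivated allyl ethers or a second shift to C5 would set in, and dienone 5 tautomerises to the hydrogen-bonded phenol.

Step 4
Reactants: 6 2-hydroxy-3-(2-methylbut-3-en-2-yl)-4,6-bis(prop-2-en-1-yloxy)benzaldehyde; 7 methyl bromoacetate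
Product: 10 methyl 7-(2-methylbut-3-en-2-yl)-4,6-bis(prop-2-en-1-yloxy)-1-benzofuran-2-carboxylate, via aryloxyacetate 8 (not isolated), via aldol adduct 9 (not isolated)
Conditions: K2CO3, DMF, 60 °C then 110 °C
Reagents that add atoms: none
Why: Rap–Stoermer-type benzofuran annulation, that is O-alkylation of the salicylaldehyde, intramolecular aldol addition of the ester enolate to the formyl group and dehydration, driven by aromatisation of the furan.

Step 5
Reactants: 10 methyl 7-(2-methylbut-3-en-2-yl)-4,6-bis(prop-2-en-1-yloxy)-1-benzofuran-2-carboxylate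
Product: 11 [7-(2-methylbut-3-en-2-yl)-4,6-bis(prop-2-en-1-yloxy)-1-benzofuran-2-yl]methanol
Conditions: i-Bu2AlH (2.5 equiv), CH2Cl2, −78 to 0 °C; aq KNaC4H4O6
Reagents that add atoms: none
Why: Hydride reduction of the ester to the primary alcohol, at a temperature where i-Bu2AlH does not hydroaluminate the isolated terminal alkenes.

Step 6
Reactants: 11 [7-(2-methylbut-3-en-2-yl)-4,6-bis(prop-2-en-1-yloxy)-1-benzofuran-2-yl]methanol; 12 1-(triphenylphosphoranylidene)propan-2-one
Product: 14 (3E)-4-[7-(2-methylbut-3-en-2-yl)-4,6-bis(prop-2-en-1-yloxy)-1-benzofuran-2-yl]but-3-en-2-one, via aldehyde 13 (not isolated)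
Conditions: MnO2 (activated, 10 equiv), toluene, reflux
Reagents that add atoms: none
Why: Tandem oxidation–Wittig olefination, in which MnO2 oxidises the furfuryl-type alcohol to aldehyde 13 and the ketone-stabilised ylide traps it in situ, which should give the E enone as stabilised ylides do.

Step 7
Reactants: 15 dimethyl malonate; 3 prenyl bromide (1-bromo-3-methylbut-2-ene)
Product: 16 dimethyl 2-(3-methylbut-2-en-1-yl)propanedioate
Conditions: NaH (1.0 equiv), THF, 0 °C; then 3 (1.0 equiv), 0 °C to rt; 15 in 1.5-fold excess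
Reagents that add atoms: none
Why: Malonic ester alkylation (SN2 at the primary allylic bromide), with the excess of malonate keeping dialkylation low.

Step 8
Reactants: 14 (3E)-4-[7-(2-methylbut-3-en-2-yl)-4,6-bis(prop-2-en-1-yloxy)-1-benzofuran-2-yl]but-3-en-2-one; 16 dimethyl 2-(3-methylbut-2-en-1-yl)propanedioate
Product: 18 methyl 6-[7-(2-methylbut-3-en-2-yl)-4,6-bis(prop-2-en-1-yloxy)-1-benzofuran-2-yl]-1-(3-methylbut-2-en-1-yl)-2,4-dioxocyclohexane-1-carboxylate (racemic; mixture of diastereomers), via Michael adduct 17 (not isolated)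
Conditions: NaOMe (1.5 equiv), MeOH, reflux; then 1 M HCl to pH 4
Reagents that add atoms: none
Why: NaOMe generates the enolate of 16, which adds 1,4 to enone 14 (Michael addition, new C4a–C5 bond of the later chroman); proton transfer in adduct 17 gives the terminal methyl-ketone enolate, which attacks one of the two geminal esters and expels methoxide (intramolecular Claisen condensation of the Dieckmann kind, new C8–C8a bond). The closest known reaction type is the Michael–Claisen synthesis of 5-arylcyclohexane-1,3-diones from arylideneacetones and malonic esters, which tolerates 2-alkylmalonates and enones with a 2-furyl group on the β-carbon. The one ring closes in a 6-exo-trig mode, and the reversible sequence is driven to the product because the 1,3-dione is deprotonated at once to an enolate that does not revert. Two stereocentres arise (the quaternary C1 and the aryl-bearing C6 of the cyclohexane) with no controlling element, so a racemic mixture of diastereomers is expected and is carried on as such, since both carbons become sp2 centres of the benzene ring. Constitution is the only thing that must be controlled, and it follows from polarity and ring size: the soft malonate carbon bonds to the β-carbon and not to the carbonyl group, and of the two ketone enolates only the methyl one can reach an ester through a six-membered transition state (the internal methylene would have to close a four-membered ring), so the prenyl-bearing carbon can only lie between the aryl-bearing carbon and a ring carbonyl.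

Step 9
Reactants: 18 methyl 6-[7-(2-methylbut-3-en-2-yl)-4,6-bis(prop-2-en-1-yloxy)-1-benzofuran-2-yl]-1-(3-methylbut-2-en-1-yl)-2,4-dioxocyclohexane-1-carboxylate
Product: 20 5-[7-(2-methylbut-3-en-2-yl)-4,6-bis(prop-2-en-1-yloxy)-1-benzofuran-2-yl]-4-(3-methylbut-2-en-1-yl)cyclohexane-1,3-dione (racemic; mixture of diastereomers), via β-keto acid 19 (not isolated)
Conditions: KOH (5 equiv), MeOH/H2O, reflux; then 2 M HCl to pH 3, 50 °C
Reagents that add atoms: none
Why: Ester saponification followed by decarboxylation of the β-keto acid through its cyclic six-membered transition state, with the dione present as its enolate in base (which shields the ring ketones from retro-Claisen cleavage) and the allyl aryl ethers inert to both base and dilute acid.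

Step 10
Reactants: 20 5-[7-(2-methylbut-3-en-2-yl)-4,6-bis(prop-2-en-1-yloxy)-1-benzofuran-2-yl]-4-(3-methylbut-2-en-1-yl)cyclohexane-1,3-dione
Product: 21 5-[7-(2-methylbut-3-en-2-yl)-4,6-bis(prop-2-en-1-yloxy)-1-benzofuran-2-yl]-2,2-dimethyl-2,3,4,4a,5,6-hexahydro-7H-chromen-7-one (racemic; mixture of diastereomers)
Conditions: TsOH·H2O (0.2 equiv), toluene, 70 °C
Reagents that add atoms: none
Why: Acid-catalysed Markovnikov hydroalkoxylation, in which protonation of the trisubstituted prenyl alkene gives a tertiary cation that the neighbouring enol oxygen captures in a six-membered ring (the closure that turns ortho-prenyl phenols into 2,2-dimethylchromans), while the three monosubstituted alkenes would have to form secondary cations and the allyl aryl ethers are acid-stable.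

Step 11
Reactants: 21 5-[7-(2-methylbut-3-en-2-yl)-4,6-bis(prop-2-en-1-yloxy)-1-benzofuran-2-yl]-2,2-dimethyl-2,3,4,4a,5,6-hexahydro-7H-chromen-7-one
Product: 25 5-[7-(2-methylbut-3-en-2-yl)-4,6-bis(prop-2-en-1-yloxy)-1-benzofuran-2-yl]-2,2-dimethyl-3,4-dihydro-2H-chromen-7-ol, via selenide 22 (not isolated), via selenoxide 23 (not isolated), via cyclohexadienone 24 (not isolated)
Conditions: LiN(iPr)2 (1.1 equiv), THF, −78 °C; PhSeCl (1.05 equiv), −78 °C; then 30% H2O2, pyridine, CH2Cl2, 0 °C to rt
Reagents that add atoms: none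
Why: Kinetic deprotonation of the vinylogous ester at the α′ methylene C6, selenenylation of the enolate, oxidation and selenoxide syn-elimination toward C5–H should give dienone 24, which tautomerises at once to the phenol; the enolate takes up PhSeCl much faster than the terminal alkenes do, and excess H2O2 with pyridine destroys the benzeneselenenic acid before it can add to them.

Step 12
Reactants: 25 5-[7-(2-methylbut-3-en-2-yl)-4,6-bis(prop-2-en-1-yloxy)-1-benzofuran-2-yl]-2,2-dimethyl-3,4-dihydro-2H-chromen-7-ol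
Product: 26 2-(7-hydroxy-2,2-dimethyl-3,4-dihydro-2H-chromen-5-yl)-7-(2-methylbut-3-en-2-yl)-1-benzofuran-4,6-diol
Conditions: Pd(PPh3)4 (5 mol %), morpholine (10 equiv), THF, rt, argon
Reagents that add atoms: none
Why: Tsuji–Trost deallylation, in which Pd(PPh3)4 (zerovalent palladium) ionises each allyl aryl ether to a π-allyl complex and a phenoxide and morpholine captures the allyl unit, under neutral conditions that leave the all-carbon 1,1-dimethylallyl group, the chroman ether and the benzofuran untouched.

Compound list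
1 | 2,4,6-trihydroxybenzaldehyde | O=Cc1c(O)cc(O)cc1O | starting material
2 | 2-hydroxy-4,6-bis(prop-2-en-1-yloxy)benzaldehyde | O=Cc1c(O)cc(OCC=C)cc1OCC=C | intermediate
3 | prenyl bromide (1-bromo-3-methylbut-2-ene) | CC(C)=CCBr | starting material
4 | 2-[(3-methylbut-2-en-1-yl)oxy]-4,6-bis(prop-2-en-1-yloxy)benzaldehyde | O=Cc1c(OCC=C(C)C)cc(OCC=C)cc1OCC=C | intermediate
5 | 5-(2-methylbut-3-en-2-yl)-6-oxo-2,4-bis(prop-2-en-1-yloxy)cyclohexa-1,3-diene-1-carbaldehyde (racemic ortho-dienone) | O=CC1=C(OCC=C)C=C(OCC=C)C(C(C)(C)C=C)C1=O | intermediate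
6 | 2-hydroxy-3-(2-methylbut-3-en-2-yl)-4,6-bis(prop-2-en-1-yloxy)benzaldehyde | O=Cc1c(O)c(C(C)(C)C=C)c(OCC=C)cc1OCC=C | intermediate
7 | methyl bromoacetate | COC(=O)CBr | starting material
8 | methyl 2-[2-formyl-6-(2-methylbut-3-en-2-yl)-3,5-bis(prop-2-en-1-yloxy)phenoxy]acetate | COC(=O)COc1c(C=O)c(OCC=C)cc(OCC=C)c1C(C)(C)C=C | intermediate
9 | methyl 3-hydroxy-7-(2-methylbut-3-en-2-yl)-4,6-bis(prop-2-en-1-yloxy)-2,3-dihydro-1-benzofuran-2-carboxylate (racemic; mixture of diastereomers) | COC(=O)C1Oc2c(C(C)(C)C=C)c(OCC=C)cc(OCC=C)c2C1O | intermediate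
10 | methyl 7-(2-methylbut-3-en-2-yl)-4,6-bis(prop-2-en-1-yloxy)-1-benzofuran-2-carboxylate | COC(=O)c1cc2c(OCC=C)cc(OCC=C)c(C(C)(C)C=C)c2o1 | intermediate
11 | [7-(2-methylbut-3-en-2-yl)-4,6-bis(prop-2-en-1-yloxy)-1-benzofuran-2-yl]methanol | OCc1cc2c(OCC=C)cc(OCC=C)c(C(C)(C)C=C)c2o1 | intermediate
12 | 1-(triphenylphosphoranylidene)propan-2-one | CC(=O)C=P(c1ccccc1)(c1ccccc1)c1ccccc1 | starting material
13 | 7-(2-methylbut-3-en-2-yl)-4,6-bis(prop-2-en-1-yloxy)-1-benzofuran-2-carbaldehyde | O=Cc1cc2c(OCC=C)cc(OCC=C)c(C(C)(C)C=C)c2o1 | intermediate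
14 | (3E)-4-[7-(2-methylbut-3-en-2-yl)-4,6-bis(prop-2-en-1-yloxy)-1-benzofuran-2-yl]but-3-en-2-one | CC(=O)/C=C/c1cc2c(OCC=C)cc(OCC=C)c(C(C)(C)C=C)c2o1 | intermediate
15 | dimethyl malonate | COC(=O)CC(=O)OC | starting material
16 | dimethyl 2-(3-methylbut-2-en-1-yl)propanedioate | COC(=O)C(CC=C(C)C)C(=O)OC | intermediate
17 | dimethyl 2-(3-methylbut-2-en-1-yl)-2-{1-[7-(2-methylbut-3-en-2-yl)-4,6-bis(prop-2-en-1-yloxy)-1-benzofuran-2-yl]-3-oxobutyl}propanedioate (racemic) | COC(=O)C(CC=C(C)C)(C(=O)OC)C(CC(C)=O)c1cc2c(OCC=C)cc(OCC=C)c(C(C)(C)C=C)c2o1 | intermediate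
18 | methyl 6-[7-(2-methylbut-3-en-2-yl)-4,6-bis(prop-2-en-1-yloxy)-1-benzofuran-2-yl]-1-(3-methylbut-2-en-1-yl)-2,4-dioxocyclohexane-1-carboxylate (racemic; mixture of diastereomers) | COC(=O)C1(CC=C(C)C)C(=O)CC(=O)CC1c1cc2c(OCC=C)cc(OCC=C)c(C(C)(C)C=C)c2o1 | intermediate
19 | 6-[7-(2-methylbut-3-en-2-yl)-4,6-bis(prop-2-en-1-yloxy)-1-benzofuran-2-yl]-1-(3-methylbut-2-en-1-yl)-2,4-dioxocyclohexane-1-carboxylic acid (racemic; mixture of diastereomers) | OC(=O)C1(CC=C(C)C)C(=O)CC(=O)CC1c1cc2c(OCC=C)cc(OCC=C)c(C(C)(C)C=C)c2o1 | intermediate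
20 | 5-[7-(2-methylbut-3-en-2-yl)-4,6-bis(prop-2-en-1-yloxy)-1-benzofuran-2-yl]-4-(3-methylbut-2-en-1-yl)cyclohexane-1,3-dione (racemic; mixture of diastereomers) | O=C1CC(=O)C(CC=C(C)C)C(c2cc3c(OCC=C)cc(OCC=C)c(C(C)(C)C=C)c3o2)C1 | intermediate
21 | 5-[7-(2-methylbut-3-en-2-yl)-4,6-bis(prop-2-en-1-yloxy)-1-benzofuran-2-yl]-2,2-dimethyl-2,3,4,4a,5,6-hexahydro-7H-chromen-7-one (racemic; mixture of diastereomers) | O=C1C=C2OC(C)(C)CCC2C(c3cc4c(OCC=C)cc(OCC=C)c(C(C)(C)C=C)c4o3)C1 | intermediate
22 | 5-[7-(2-methylbut-3-en-2-yl)-4,6-bis(prop-2-en-1-yloxy)-1-benzofuran-2-yl]-2,2-dimethyl-6-(phenylselanyl)-2,3,4,4a,5,6-hexahydro-7H-chromen-7-one (racemic; mixture of diastereomers) | O=C1C=C2OC(C)(C)CCC2C(c3cc4c(OCC=C)cc(OCC=C)c(C(C)(C)C=C)c4o3)C1[Se]c1ccccc1 | intermediate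
23 | 6-(benzeneseleninyl)-5-[7-(2-methylbut-3-en-2-yl)-4,6-bis(prop-2-en-1-yloxy)-1-benzofuran-2-yl]-2,2-dimethyl-2,3,4,4a,5,6-hexahydro-7H-chromen-7-one (mixture of diastereomers) | O=C1C=C2OC(C)(C)CCC2C(c3cc4c(OCC=C)cc(OCC=C)c(C(C)(C)C=C)c4o3)C1[Se](=O)c1ccccc1 | intermediate
24 | 5-[7-(2-methylbut-3-en-2-yl)-4,6-bis(prop-2-en-1-yloxy)-1-benzofuran-2-yl]-2,2-dimethyl-2,3,4,4a-tetrahydro-7H-chromen-7-one (racemic) | O=C1C=C2OC(C)(C)CCC2C(c3cc4c(OCC=C)cc(OCC=C)c(C(C)(C)C=C)c4o3)=C1 | intermediate
25 | 5-[7-(2-methylbut-3-en-2-yl)-4,6-bis(prop-2-en-1-yloxy)-1-benzofuran-2-yl]-2,2-dimethyl-3,4-dihydro-2H-chromen-7-ol | C=CC(C)(C)c1c(OCC=C)cc(OCC=C)c2cc(-c3cc(O)cc4c3CCC(C)(C)O4)oc12 | intermediate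
26 | 2-(7-hydroxy-2,2-dimethyl-3,4-dihydro-2H-chromen-5-yl)-7-(2-methylbut-3-en-2-yl)-1-benzofuran-4,6-diol | C=CC(C)(C)c1c(O)cc(O)c2cc(-c3cc(O)cc4c3CCC(C)(C)O4)oc12 | target

Total steps: 12. Longest linear sequence: 11 steps (steps 1 to 6 and 8 to 12; step 7 is a one-step side branch).

Steps most likely to fail

1. Step 8. The conjugate addition of a fully substituted malonate carbanion is slow and reversible, so retro-addition and self-condensation of the enone through its own methyl enolate may outrun the ring closure. Fallback: the same two bonds are made with the unhindered parent malonate and the prenyl group is put on afterwards. Setting out from 14 and 15, NaOMe in MeOH at reflux should give methyl 6-[7-(2-methylbut-3-en-2-yl)-4,6-bis(prop-2-en-1-yloxy)-1-benzofuran-2-yl]-2,4-dioxocyclohexane-1-carboxylate F1. Its dianion (LiN(iPr)2, 2.2 equiv, THF, −78 to 0 °C) is then alkylated with prenyl bromide 3 at the last-formed and most nucleophilic carbon, the one that carries the ester (dianion alkylation of a β-dicarbonyl compound). This comes back to the route at 18.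

2. Step 3. The sigmatropic process may not stop after the first [3,3] shift (onward migration of the dimethylallyl group to C5 on long heating), and if the temperature has to be raised to reach full conversion the second chelated ether, the allyl group on O6, may begin to rearrange as well. Fallback: the rearrangement is carried out before any other allylic ether is present. Setting out from 1, chloromethyl methyl ether with K2CO3 in acetone should give 2-hydroxy-4,6-bis(methoxymethoxy)benzaldehyde F2. Prenyl bromide 3 with K2CO3 in DMF gives 4,6-bis(methoxymethoxy)-2-[(3-methylbut-2-en-1-yl)oxy]benzaldehyde F3. Eu(fod)3 in CHCl3, which can now be driven with more catalyst, gives 2-hydroxy-4,6-bis(methoxymethoxy)-3-(2-methylbut-3-en-2-yl)benzaldehyde F4. Annulation with 7 (K2CO3, DMF) gives methyl 4,6-bis(methoxymethoxy)-7-(2-methylbut-3-en-2-yl)-1-benzofuran-2-carboxylate F5. HCl in MeOH at 40 °C removes both acetals to give methyl 4,6-dihydroxy-7-(2-methylbut-3-en-2-yl)-1-benzofuran-2-carboxylate F6, and allyl bromide with K2CO3 in DMF comes back to the route at 10.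

3. Step 11. The electrophilic selenium species (PhSeCl, or the benzeneselenenic acid released in the elimination) may add across one of the three terminal alkenes, and the peroxide may over-oxidise the electron-rich product. Fallback: sulfur in place of selenium and no external oxidant. Setting out from 21, the lithium enolate (LiN(iPr)2, 2.2 equiv, THF, −78 °C) is sulfinylated with methyl benzenesulfinate to 6-(benzenesulfinyl)-5-[7-(2-methylbut-3-en-2-yl)-4,6-bis(prop-2-en-1-yloxy)-1-benzofuran-2-yl]-2,2-dimethyl-2,3,4,4a,5,6-hexahydro-7H-chromen-7-one F7. Heating in toluene at 90 °C over CaCO3 should bring about sulfoxide syn-elimination to dienone 24, whose tautomerisation comes back to the route at 25.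

Further compounds
F1 | step 8 | methyl 6-[7-(2-methylbut-3-en-2-yl)-4,6-bis(prop-2-en-1-yloxy)-1-benzofuran-2-yl]-2,4-dioxocyclohexane-1-carboxylate (racemic; mixture of diastereomers) | COC(=O)C1C(=O)CC(=O)CC1c1cc2c(OCC=C)cc(OCC=C)c(C(C)(C)C=C)c2o1
F2 | step 3 | 2-hydroxy-4,6-bis(methoxymethoxy)benzaldehyde | O=Cc1c(O)cc(OCOC)cc1OCOC
F3 | step 3 | 4,6-bis(methoxymethoxy)-2-[(3-methylbut-2-en-1-yl)oxy]benzaldehyde | O=Cc1c(OCC=C(C)C)cc(OCOC)cc1OCOC
F4 | step 3 | 2-hydroxy-4,6-bis(methoxymethoxy)-3-(2-methylbut-3-en-2-yl)benzaldehyde | O=Cc1c(O)c(C(C)(C)C=C)c(OCOC)cc1OCOC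
F5 | step 3 | methyl 4,6-bis(methoxymethoxy)-7-(2-methylbut-3-en-2-yl)-1-benzofuran-2-carboxylate | COC(=O)c1cc2c(OCOC)cc(OCOC)c(C(C)(C)C=C)c2o1
F6 | step 3 | methyl 4,6-dihydroxy-7-(2-methylbut-3-en-2-yl)-1-benzofuran-2-carboxylate | COC(=O)c1cc2c(O)cc(O)c(C(C)(C)C=C)c2o1
F7 | step 11 | 6-(benzenesulfinyl)-5-[7-(2-methylbut-3-en-2-yl)-4,6-bis(prop-2-en-1-yloxy)-1-benzofuran-2-yl]-2,2-dimethyl-2,3,4,4a,5,6-hexahydro-7H-chromen-7-one (mixture of diastereomers) | O=C1C=C2OC(C)(C)CCC2C(c3cc4c(OCC=C)cc(OCC=C)c(C(C)(C)C=C)c4o3)C1S(=O)c1ccccc1
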